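**Retrosynthetic overview**
- Target 10 comes from 9 by hydrogenolysis of two aryl benzyl ethers; 9 comes from 8 by acetylation of its only primary alcohol.
- The oxolane (the only ring formed) is closed last through its C2–O1 bond: dehydrogenative benzylic C–H cycloetherification of acyclic triol 7, which sets C2.
- Triol 7 comes from epoxy diol 6 and benzylic Grignard reagent 3 by SN2 opening with inversion (sets C3); 6 comes from E-enediol 5 by Sharpless epoxidation (sets the tertiary C4–O centre).
- Enediol 5 comes from anti-carbomagnesiation of but-2-yne-1,4-diol 4 with 3; 3 is made once from chloride 2 (from alcohol 1) and used in both C–C bond-forming steps.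

Assumption: lignan locants are used beside ring numbers (C7 = C2, C8 = C3, C8' = C4, C9' = C5, C9 = the CH2OAc carbon, C7' = the benzylic CH2 on C4); 1, 4 and D-(−)-diisopropyl tartrate are bought.

**Step 1**
Reactants: 1 4-(benzyloxy)-3-methoxybenzyl alcohol
Product: 2 4-(benzyloxy)-3-methoxybenzyl chloride
Conditions: SOCl2 (1.2 equiv), CH2Cl2, 0 °C, 1 h; used crude the same day
Reagents that add atoms: thionyl chloride, O=S(Cl)Cl
Why: Deoxychlorination of an electron-rich benzylic alcohol through its chlorosulfite is fast and clean at 0 °C; no stereocenter is involved.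

**Step 2**
Reactants: 2 4-(benzyloxy)-3-methoxybenzyl chloride
Product: 3 [4-(benzyloxy)-3-methoxybenzyl]magnesium chloride (about 0.4 M stock solution)
Conditions: Mg turnings (2.5 equiv), 2-MeTHF, 0 °C, slow addition of 2 over 3 h; titrated, kept under argon at −20 °C; one portion for step 3, one for step 5
Reagents that add atoms: magnesium, [Mg]
Why: Grignard formation by insertion of magnesium into the benzylic C–Cl bond; slow addition at 0 °C in 2-MeTHF over excess metal suppresses Wurtz homocoupling, and the aryl benzyl ether is inert.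

**Step 3**
Reactants: 3 [4-(benzyloxy)-3-methoxybenzyl]magnesium chloride; 4 but-2-yne-1,4-diol
Product: 5 (E)-2-[4-(benzyloxy)-3-methoxybenzyl]but-2-ene-1,4-diol
Conditions: 3 (3.3 equiv), CuI (10 mol %), THF/2-MeTHF, 0 to 50 °C; then cold 1 M HCl
Reagents that add atoms: none
Why: Chelation-controlled anti-carbomagnesiation of a propargylic alkoxide places the benzyl group on the carbon next to one CH2O and trans to the new vinylic hydrogen, so protonation gives only the E-enediol (CH2OH groups trans); the diol is symmetric, so there is no regiochemical issue.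

**Step 4**
Reactants: 5 (E)-2-[4-(benzyloxy)-3-methoxybenzyl]but-2-ene-1,4-diol
Product: 6 [(2R,3R)-2-[4-(benzyloxy)-3-methoxybenzyl]oxirane-2,3-diyl]dimethanol
Conditions: Ti(OiPr)4 (20 mol %), D-(−)-diisopropyl tartrate (24 mol %), t-BuOOH (2 equiv, decane), 4 Å molecular sieves, CH2Cl2, −20 °C
Reagents that add atoms: tert-butyl hydroperoxide, CC(C)(C)OO
Why: Sharpless asymmetric epoxidation; in the E-diol both allylic hydroxyls direct to the same alkene face, and because the L-(+)-tartrate gives the (2S,3S) epoxy alcohol from E-allylic alcohols and the priority order at both carbons is the same here, the D-(−)-ester gives (2R,3R), fixing the tertiary C–O stereocenter (later C4) and the epoxide carbon that becomes C3.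

**Step 5**
Reactants: 6 [(2R,3R)-2-[4-(benzyloxy)-3-methoxybenzyl]oxirane-2,3-diyl]dimethanol; 3 [4-(benzyloxy)-3-methoxybenzyl]magnesium chloride
Product: 7 (2S,3S)-2,3-bis[4-(benzyloxy)-3-methoxybenzyl]butane-1,2,4-triol
Conditions: 3 (4 equiv), CuI (10 mol %), THF/2-MeTHF, −30 to 0 °C; then cold 1 M HCl
Reagents that add atoms: none
Why: Copper-catalysed SN2 opening of the epoxide by the Grignard reagent can only occur at the CH carbon (the other epoxide carbon is fully substituted) and proceeds with inversion, which sets C3 and leaves the tertiary C–O bond untouched; low temperature and copper catalysis keep chloride opening by the magnesium salts in check.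

**Step 6**
Reactants: 7 (2S,3S)-2,3-bis[4-(benzyloxy)-3-methoxybenzyl]butane-1,2,4-triol
Product: 8 [(2S,3R,4S)-2-[4-(benzyloxy)-3-methoxyphenyl]-4-[4-(benzyloxy)-3-methoxybenzyl]-4-hydroxytetrahydrofuran-3-yl]methanol (4,4'-di-O-benzylolivil)
Conditions: DDQ (1.1 equiv), 2,6-di-tert-butylpyridine (2 equiv), 4 Å molecular sieves, CH2Cl2, −20 to 0 °C
Reagents that add atoms: none
Why: Proposed new method: site-selective dehydrogenative benzylic C–H to C–O cycloetherification on an unprotected 1,2,4-triol carrying two equally electron-rich ArCH2 groups; the quinone forms a charge-transfer complex with either ring, but hydride transfer should be faster from C7 than from C7', because C7' is neopentylic and a cation there is destabilised by the adjacent tertiary C–OH dipole; the C7 cation is captured 5-exo by the primary C9' hydroxyl (no other hydroxyl can reach it through a five-membered ring) with the aryl group trans to the C3 CH2OH, giving (2S); the hindered base keeps the medium non-acidic so that neither Friedel–Crafts closure onto the other ring nor re-ionisation of the product occurs, and allylic strain in the would-be planar oxocarbenium should slow over-oxidation of the product ether; the closest known reaction type is DDQ-mediated benzylic hydride abstraction with alcohol capture, as used on single-site arylalkanols and in cleavage of p-methoxybenzyl ethers.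

**Step 7**
Reactants: 8 4,4'-di-O-benzylolivil
Product: 9 [(2S,3R,4S)-2-[4-(benzyloxy)-3-methoxyphenyl]-4-[4-(benzyloxy)-3-methoxybenzyl]-4-hydroxytetrahydrofuran-3-yl]methyl acetate
Conditions: Ac2O (1.2 equiv), pyridine, CH2Cl2, 0 °C
Reagents that add atoms: acetic anhydride, CC(=O)OC(C)=O
Why: Chemoselective O-acetylation of the single primary alcohol; the hindered tertiary alcohol does not react without forcing conditions and no stereocenter is touched.

**Step 8**
Reactants: 9 di-O-benzylolivil 9-acetate
Product: 10 [(2S,3R,4S)-4-hydroxy-2-(4-hydroxy-3-methoxyphenyl)-4-(4-hydroxy-3-methoxybenzyl)tetrahydrofuran-3-yl]methyl acetate (olivil monoacetate)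
Conditions: H2 (1 atm), 10% Pd/C, EtOAc, rt, stopped at full conversion; neutral work-up
Reagents that add atoms: none
Why: Catalytic hydrogenolysis cleaves the two aryl benzyl ethers much faster than the cyclic benzylic ether under neutral 1 atm conditions, and the acetate and tertiary alcohol are inert; avoiding acid prevents rearrangement to the aryltetralin (cyclo-olivil type).

**Compound list**
1 | 4-(benzyloxy)-3-methoxybenzyl alcohol | OCc1ccc(OCc2ccccc2)c(OC)c1 | starting material
2 | 4-(benzyloxy)-3-methoxybenzyl chloride | ClCc1ccc(OCc2ccccc2)c(OC)c1 | intermediate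
3 | [4-(benzyloxy)-3-methoxybenzyl]magnesium chloride | Cl[Mg]Cc1ccc(OCc2ccccc2)c(OC)c1 | intermediate
4 | but-2-yne-1,4-diol | OCC#CCO | starting material
5 | (E)-2-[4-(benzyloxy)-3-methoxybenzyl]but-2-ene-1,4-diol | OC/C=C(/CO)Cc1ccc(OCc2ccccc2)c(OC)c1 | intermediate
6 | [(2R,3R)-2-[4-(benzyloxy)-3-methoxybenzyl]oxirane-2,3-diyl]dimethanol | OC[C@@]1(Cc2ccc(OCc3ccccc3)c(OC)c2)O[C@@H]1CO | intermediate
7 | (2S,3S)-2,3-bis[4-(benzyloxy)-3-methoxybenzyl]butane-1,2,4-triol | OC[C@](O)(Cc1ccc(OCc2ccccc2)c(OC)c1)[C@H](CO)Cc1ccc(OCc2ccccc2)c(OC)c1 | intermediate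
8 | [(2S,3R,4S)-2-[4-(benzyloxy)-3-methoxyphenyl]-4-[4-(benzyloxy)-3-methoxybenzyl]-4-hydroxytetrahydrofuran-3-yl]methanol | COc1cc(C[C@@]2(O)CO[C@H](c3ccc(OCc4ccccc4)c(OC)c3)[C@H]2CO)ccc1OCc1ccccc1 | intermediate
9 | [(2S,3R,4S)-2-[4-(benzyloxy)-3-methoxyphenyl]-4-[4-(benzyloxy)-3-methoxybenzyl]-4-hydroxytetrahydrofuran-3-yl]methyl acetate | COc1cc(C[C@@]2(O)CO[C@H](c3ccc(OCc4ccccc4)c(OC)c3)[C@H]2COC(C)=O)ccc1OCc1ccccc1 | intermediate
10 | [(2S,3R,4S)-4-hydroxy-2-(4-hydroxy-3-methoxyphenyl)-4-(4-hydroxy-3-methoxybenzyl)tetrahydrofuran-3-yl]methyl acetate (olivil monoacetate) | COc1cc(C[C@@]2(O)CO[C@H](c3ccc(O)c(OC)c3)[C@H]2COC(C)=O)ccc1O | target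

**Step count and risks**
Total steps: 8. Longest linear sequence: 8 (1 → 2 → 3 → 5 → 6 → 7 → 8 → 9 → 10; Grignard reagent 3 is used in steps 3 and 5).

The three steps most likely to fail:

1. Step 6 (the proposed new cycloetherification). The risks are hydride abstraction at C7' (which would give the regioisomeric oxolane through the C9 hydroxyl), over-oxidation of the product benzylic ether, and Friedel–Crafts closure onto the second ring. The fallback uses known chemistry, sets out from 6 and comes back to the route at 8; it brings C7 in at the aldehyde oxidation level so that no C–H oxidation is needed. Copper-catalysed opening of 6 with CH2=CHMgBr (CuI cat., THF, −30 to 0 °C) gives (2S,3S)-2-[4-(benzyloxy)-3-methoxybenzyl]-3-ethenylbutane-1,2,4-triol F1. Ozonolysis with a controlled amount of ozone (O3, CH2Cl2/MeOH, −78 °C, then Me2S) gives the cyclic hemiacetal (3S,4S)-4-[4-(benzyloxy)-3-methoxybenzyl]-3-(hydroxymethyl)oxolane-2,4-diol F2. Excess [4-(benzyloxy)-3-methoxyphenyl]magnesium bromide F3, made from commercial 1-(benzyloxy)-4-bromo-2-methoxybenzene and Mg in THF, adds to the open aldehyde form to give (2S,3R)-2-[4-(benzyloxy)-3-methoxybenzyl]-3-{[4-(benzyloxy)-3-methoxyphenyl](hydroxy)methyl}butane-1,2,4-triol F4 as a C7 epimer mixture. Brief treatment with camphorsulfonic acid (5 mol %, CH2Cl2, 0 °C) ionises the benzylic alcohol and closes the ring through the primary C9' hydroxyl to the 2,3-trans product 8.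

2. Step 4 (asymmetric epoxidation of a free 1,4-diol). The second hydroxyl may bridge titanium centres and lower rate or enantiomeric excess. The fallback sets out from 5 and comes back to the route at 6; it uses a reagent-controlled epoxidation that needs no free hydroxyl. Compound 5 is silylated (t-BuMe2SiCl, imidazole, DMF) to (E)-2-[4-(benzyloxy)-3-methoxybenzyl]-1,4-bis[(tert-butyldimethylsilyl)oxy]but-2-ene F5. This is epoxidised with the D-fructose-derived Shi ketone (30 mol %), KHSO5 and K2CO3 in MeCN/dimethoxymethane/H2O at 0 °C to (2R,3R)-2-[4-(benzyloxy)-3-methoxybenzyl]-2,3-bis{[(tert-butyldimethylsilyl)oxy]methyl}oxirane F6. The facial sense is the one this ketone shows with trans-disubstituted and trisubstituted olefins; should it prove opposite, the enantiomeric ketone is used. Bu4NF in THF then returns 6.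

3. Step 3 (carbomagnesiation). The risks are sluggish addition to the poorly soluble dialkoxide and consumption of a large excess of the benzylic Grignard reagent. The fallback sets out from 4 and comes back to the route at 5; it replaces carbometalation by hydrometalation and cross-coupling. trans-Hydroalumination of 4 with NaAlH2(OCH2CH2OCH3)2 in THF followed by I2 gives (Z)-2-iodobut-2-ene-1,4-diol F7. Negishi coupling of this iodide with [4-(benzyloxy)-3-methoxybenzyl]zinc chloride F8 (from 2, Zn dust and LiCl in THF), catalysed by Pd(OAc)2 (2 mol %) and SPhos (4 mol %) in THF at rt, gives 5 with retention of alkene geometry.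

**Further compounds**
F1 | step 6 | (2S,3S)-2-[4-(benzyloxy)-3-methoxybenzyl]-3-ethenylbutane-1,2,4-triol | OC[C@](O)(Cc1ccc(OCc2ccccc2)c(OC)c1)[C@H](CO)C=C
F2 | step 6 | (3S,4S)-4-[4-(benzyloxy)-3-methoxybenzyl]-3-(hydroxymethyl)oxolane-2,4-diol (anomer mixture) | COc1cc(C[C@@]2(O)COC(O)[C@H]2CO)ccc1OCc1ccccc1
F3 | step 6 | [4-(benzyloxy)-3-methoxyphenyl]magnesium bromide | Br[Mg]c1ccc(OCc2ccccc2)c(OC)c1
F4 | step 6 | (2S,3R)-2-[4-(benzyloxy)-3-methoxybenzyl]-3-{[4-(benzyloxy)-3-methoxyphenyl](hydroxy)methyl}butane-1,2,4-triol (C7 epimer mixture) | OC[C@](O)(Cc1ccc(OCc2ccccc2)c(OC)c1)[C@H](CO)C(O)c1ccc(OCc2ccccc2)c(OC)c1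
F5 | step 4 | (E)-2-[4-(benzyloxy)-3-methoxybenzyl]-1,4-bis[(tert-butyldimethylsilyl)oxy]but-2-ene | CC(C)(C)[Si](C)(C)OC/C=C(/CO[Si](C)(C)C(C)(C)C)Cc1ccc(OCc2ccccc2)c(OC)c1
F6 | step 4 | (2R,3R)-2-[4-(benzyloxy)-3-methoxybenzyl]-2,3-bis{[(tert-butyldimethylsilyl)oxy]methyl}oxirane | CC(C)(C)[Si](C)(C)OC[C@@]1(Cc2ccc(OCc3ccccc3)c(OC)c2)O[C@@H]1CO[Si](C)(C)C(C)(C)C
F7 | step 3 | (Z)-2-iodobut-2-ene-1,4-diol | OC/C=C(/CO)I
F8 | step 3 | [4-(benzyloxy)-3-methoxybenzyl]zinc chloride | Cl[Zn]Cc1ccc(OCc2ccccc2)c(OC)c1
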